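**Retrosynthetic overview**

- The strategy rests on one feature: chroman carbon C3 is bonded directly to quinone carbon C1′. A C2=C3 double bond at that site is therefore a vinylquinone, conjugated through C1′=C6′ to the C5′ carbonyl, so C2 is electrophilic towards the C8a hydroxyl and C3 becomes the carbon end of a C5′ dienol.
- Last disconnection: O1–C2 (pyran ring) together with the C3–H bond, by 6-endo oxa-conjugate addition and catalyst-controlled protonation of the open-chain vinylquinone.
- The vinylquinone comes from the corresponding hydroquinone tetraphenol by neutral oxidation; the tetraphenol comes from its silyl ethers by buffered fluoride under argon, so that phenoxide and quinone never coexist.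
- C4–C4a is made by aromatic Claisen rearrangement of an aryl 2-arylallyl ether (Mitsunobu O-alkylation); C3–C1′ is made by Suzuki coupling of a B-ring boronate with 2-bromoallyl alcohol.
- Both benzene rings are bought (2,3-dimethoxyphenol for ring B, 2,6-dimethoxyphenol for ring A); the pyran ring is the only ring formed and is formed last.

Key step: step 13

Numbering used: chroman O1, C2, C3, C4, C4a, C5–C8, C8a; quinone C1′ (bonded to C3), C2′ and C5′ (carbonyls), C3′ and C4′ (OMe), C6′ (H). TIPS = triisopropylsilyl.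

Assumption: the face to which a given enantiomer of the phosphoric acid delivers the proton cannot be predicted with confidence; the TRIP enantiomer to be used is the one that proves to induce the required (S) configuration.

**Route**

Step 1
Reactants: 1 2,3-dimethoxyphenol
Product: 2 2,3-dimethoxy-1,4-benzoquinone
Conditions: (KSO3)2NO (2.2 equiv), KH2PO4, H2O/acetone, 0 °C to rt
Reagents that add atoms: potassium nitrosodisulfonate (Fremy's salt), [K+].[K+].[O]N(S(=O)(=O)[O-])S(=O)(=O)[O-]
Why: Teuber oxidation, in which the nitroxyl radical removes the phenolic hydrogen and a second equivalent couples at the free para carbon, should give the p-quinone.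

Step 2
Reactants: 2 2,3-dimethoxy-1,4-benzoquinone
Product: 3 2,3-dimethoxybenzene-1,4-diol
Conditions: Na2S2O4, EtOAc/H2O, rt, Ar
Reagents that add atoms: none
Why: Dithionite reduction of a quinone to its hydroquinone is a clean two-electron reduction and nothing else in the molecule is reducible.

Step 3
Reactants: 3 2,3-dimethoxybenzene-1,4-diol
Product: 4 1,4-bis(triisopropylsilyloxy)-2,3-dimethoxybenzene
Conditions: TIPSCl (2.4 equiv), imidazole, DMF, 40 °C, Ar
Reagents that add atoms: triisopropylsilyl chloride, CC(C)[Si](Cl)(C(C)C)C(C)C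
Why: Imidazole-mediated silylation of both phenols should proceed normally, and aryl TIPS ethers are chosen because they tolerate organolithiums, aqueous base and 190 °C and are later removed by fluoride without acid.

Step 4
Reactants: 4 1,4-bis(triisopropylsilyloxy)-2,3-dimethoxybenzene
Product: 5 1-bromo-3,4-dimethoxy-2,5-bis(triisopropylsilyloxy)benzene
Conditions: NBS (1.0 equiv), MeCN, 0 °C, dark
Reagents that add atoms: N-bromosuccinimide, O=C1CCC(=O)N1Br
Why: Electrophilic aromatic bromination should give one monobromide because the two ring C–H positions are equivalent by symmetry and each is para to a methoxy group.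

Step 5
Reactants: 5 1-bromo-3,4-dimethoxy-2,5-bis(triisopropylsilyloxy)benzene
Product: 7 2-[3,4-dimethoxy-2,5-bis(triisopropylsilyloxy)phenyl]-4,4,5,5-tetramethyl-1,3,2-dioxaborolane, via aryllithium 6 (not isolated)
Conditions: n-BuLi, THF, −78 °C; then i-PrOBpin, −78 °C to rt; aq. NH4Cl
Reagents that add atoms: 2-isopropoxy-4,4,5,5-tetramethyl-1,3,2-dioxaborolane, CC(C)OB1OC(C)(C)C(C)(C)O1
Why: Bromine–lithium exchange followed by borylation should be clean at −78 °C, where the bulky TIPS group is not expected to migrate from oxygen to the lithiated carbon (retro-Brook).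

Step 6
Reactants: 7 2-[3,4-dimethoxy-2,5-bis(triisopropylsilyloxy)phenyl]-4,4,5,5-tetramethyl-1,3,2-dioxaborolane; 8 2-bromoprop-2-en-1-ol
Product: 9 2-[3,4-dimethoxy-2,5-bis(triisopropylsilyloxy)phenyl]prop-2-en-1-ol
Conditions: Pd(OAc)2 (3 mol%), SPhos (6 mol%), K3PO4, THF/H2O 10:1, 60 °C
Reagents that add atoms: none
Why: Suzuki–Miyaura coupling of an alkenyl bromide with an ortho-substituted, electron-rich arylboronate is well served by SPhos, and the free allylic alcohol and the aryl TIPS ethers should tolerate the mild phosphate base.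

Step 7
Reactants: 10 2,6-dimethoxyphenol
Product: 11 (2,6-dimethoxyphenoxy)triisopropylsilane
Conditions: TIPSCl (1.3 equiv), imidazole, DMF, 50 °C
Reagents that add atoms: triisopropylsilyl chloride, CC(C)[Si](Cl)(C(C)C)C(C)C
Why: Silylation of the hindered phenol masks the future C7 hydroxyl with a group that does not direct metalation and has no ortho hydrogen next to it.

Step 8
Reactants: 11 (2,6-dimethoxyphenoxy)triisopropylsilane
Product: 14 2,4-dimethoxy-3-(triisopropylsilyloxy)phenol, via aryllithium 12 (not isolated), via lithium aryltrimethoxyborate 13 (not isolated)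
Conditions: n-BuLi, TMEDA, Et2O, 0 °C to rt; B(OMe)3, −78 °C to rt; then AcOH, 30% H2O2, 0 °C
Reagents that add atoms: hydrogen peroxide, OO
Why: Directed ortho-metalation should occur only at the equivalent positions next to a methoxy group, and borylation with oxidative C-to-O migration then places the hydroxyl that becomes the C8a oxygen.

Step 9
Reactants: 14 2,4-dimethoxy-3-(triisopropylsilyloxy)phenol; 9 2-[3,4-dimethoxy-2,5-bis(triisopropylsilyloxy)phenyl]prop-2-en-1-ol
Product: 15 1-({2-[3,4-dimethoxy-2,5-bis(triisopropylsilyloxy)phenyl]prop-2-en-1-yl}oxy)-2,4-dimethoxy-3-(triisopropylsilyloxy)benzene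
Conditions: PPh3, DIAD, THF, 0 °C to rt
Reagents that add atoms: none
Why: Mitsunobu etherification of a phenol with a primary allylic alcohol is reliable, and direct and allylic substitution of the symmetrical 2-arylallyl unit give the same ether.

Step 10
Reactants: 15 1-({2-[3,4-dimethoxy-2,5-bis(triisopropylsilyloxy)phenyl]prop-2-en-1-yl}oxy)-2,4-dimethoxy-3-(triisopropylsilyloxy)benzene
Product: 17 6-{2-[3,4-dimethoxy-2,5-bis(triisopropylsilyloxy)phenyl]prop-2-en-1-yl}-2,4-dimethoxy-3-(triisopropylsilyloxy)phenol, via Claisen dienone 16 (not isolated)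
Conditions: PhNEt2, 190 °C, sealed tube, Ar
Reagents that add atoms: none
Why: The aromatic Claisen rearrangement ([3,3]-sigmatropic shift) should deliver the allyl terminus to C4a, the only ortho carbon that bears hydrogen and can re-aromatise, while the amine solvent keeps the medium free of acid so that the new phenol does not add to the electron-rich styrene.

Step 11
Reactants: 17 6-{2-[3,4-dimethoxy-2,5-bis(triisopropylsilyloxy)phenyl]prop-2-en-1-yl}-2,4-dimethoxy-3-(triisopropylsilyloxy)phenol
Product: 18 5-[3-(2,4-dihydroxy-3,5-dimethoxyphenyl)prop-1-en-2-yl]-2,3-dimethoxybenzene-1,4-diol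
Conditions: TBAF (3.6 equiv), AcOH (3.6 equiv), degassed THF, 0 °C to rt, Ar; degassed aq. NH4Cl/Na2S2O4 work-up
Reagents that add atoms: none
Why: Fluoride cleavage of the three aryl silyl ethers under acetic acid buffer and exclusion of oxygen should release the tetraphenol without strong acid (which would trigger Markovnikov closure onto the styrene) and without forming quinone in a basic medium.

Step 12
Reactants: 18 5-[3-(2,4-dihydroxy-3,5-dimethoxyphenyl)prop-1-en-2-yl]-2,3-dimethoxybenzene-1,4-diol
Product: 19 5-[3-(2,4-dihydroxy-3,5-dimethoxyphenyl)prop-1-en-2-yl]-2,3-dimethoxy-1,4-benzoquinone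
Conditions: Ag2O (1.1 equiv), Na2SO4, CH2Cl2, 0 °C, dark, about 10 min; filtration through Celite under Ar; cold filtrate used at once
Reagents that add atoms: none
Why: Silver(I) oxide oxidation of a hydroquinone is selective here because only ring B has a para-dihydroxy pair (the ring A hydroxyls are meta to each other), and the neutral heterogeneous conditions with immediate use limit uncatalysed cyclisation.

Step 13
Reactants: 19 5-[3-(2,4-dihydroxy-3,5-dimethoxyphenyl)prop-1-en-2-yl]-2,3-dimethoxy-1,4-benzoquinone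
Product: 21 5-[(3S)-7-hydroxy-6,8-dimethoxy-3,4-dihydro-2H-chromen-3-yl]-2,3-dimethoxy-1,4-benzoquinone, via dienol 20 (not isolated)
Conditions: TRIP (10 mol%, enantiomer chosen to give 3S), CH2Cl2/toluene 1:4, −60 °C, 0.01 M, Ar, dark; cold filtration through a short silica pad
Reagents that add atoms: none
Why: Proposed new method: the phosphoric acid is expected to hydrogen-bond the C5′ carbonyl through P–OH and the C8a hydroxyl through P=O, so that the phenol oxygen adds to the terminal vinyl carbon C2 in a 1,6-conjugate addition to give dienol 20 (exocyclic C3=C1′, C5′–OH), after which the same catalyst, held at the C5′ hydroxyl, passes the proton to C3 and the quinone is regenerated. The closest known reaction types are phosphoric acid-catalysed conjugate additions of phenols and naphthols to quinones, oxa-Michael cyclisations of phenols to chromans, and conjugate addition–enantioselective protonation cascades of α-branched vinyl ketones and vinyl azaarenes under chiral Brønsted acid catalysis. The pyran ring closes in 6-endo-trig mode by formation of O1–C2. The C3 stereocentre is set in the protonation, the face being chosen by the 3,3′-aryl pocket of the binaphthyl phosphate while it is bound to the dienol hydroxyl. Attack at C2 rather than at ring carbon C6′ (seven-membered ring) or at C3 (5-exo, cation next to the quinone) is secured by ring size and by the electron-poor quinone, while C-protonation must outrun the 1,5-hydrogen shift from C4 that would give the aromatic isoflav-3-ene hydroquinone and the catalysed path must outrun the uncatalysed one, which low temperature, high dilution and a non-basic, weakly polar medium are meant to ensure. No step follows, so the product is to be isolated cold and under neutral conditions to avoid racemisation through the reverse tautomerisation.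

**Compound list**

1 | 2,3-dimethoxyphenol | COc1cccc(O)c1OC | starting material
2 | 2,3-dimethoxy-1,4-benzoquinone | COC1=C(OC)C(=O)C=CC1=O | intermediate
3 | 2,3-dimethoxybenzene-1,4-diol | COc1c(O)ccc(O)c1OC | intermediate
4 | 1,4-bis(triisopropylsilyloxy)-2,3-dimethoxybenzene | COc1c(O[Si](C(C)C)(C(C)C)C(C)C)ccc(O[Si](C(C)C)(C(C)C)C(C)C)c1OC | intermediate
5 | 1-bromo-3,4-dimethoxy-2,5-bis(triisopropylsilyloxy)benzene | COc1c(O[Si](C(C)C)(C(C)C)C(C)C)cc(Br)c(O[Si](C(C)C)(C(C)C)C(C)C)c1OC | intermediate
6 | [3,4-dimethoxy-2,5-bis(triisopropylsilyloxy)phenyl]lithium | COc1c(O[Si](C(C)C)(C(C)C)C(C)C)cc([Li])c(O[Si](C(C)C)(C(C)C)C(C)C)c1OC | intermediate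
7 | 2-[3,4-dimethoxy-2,5-bis(triisopropylsilyloxy)phenyl]-4,4,5,5-tetramethyl-1,3,2-dioxaborolane | COc1c(O[Si](C(C)C)(C(C)C)C(C)C)cc(B2OC(C)(C)C(C)(C)O2)c(O[Si](C(C)C)(C(C)C)C(C)C)c1OC | intermediate
8 | 2-bromoprop-2-en-1-ol | OCC(Br)=C | starting material
9 | 2-[3,4-dimethoxy-2,5-bis(triisopropylsilyloxy)phenyl]prop-2-en-1-ol | C=C(CO)c1cc(O[Si](C(C)C)(C(C)C)C(C)C)c(OC)c(OC)c1O[Si](C(C)C)(C(C)C)C(C)C | intermediate
10 | 2,6-dimethoxyphenol | COc1cccc(OC)c1O | starting material
11 | (2,6-dimethoxyphenoxy)triisopropylsilane | COc1cccc(OC)c1O[Si](C(C)C)(C(C)C)C(C)C | intermediate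
12 | [2,4-dimethoxy-3-(triisopropylsilyloxy)phenyl]lithium | COc1ccc([Li])c(OC)c1O[Si](C(C)C)(C(C)C)C(C)C | intermediate
13 | lithium trimethoxy[2,4-dimethoxy-3-(triisopropylsilyloxy)phenyl]borate | [Li+].COc1ccc([B-](OC)(OC)OC)c(OC)c1O[Si](C(C)C)(C(C)C)C(C)C | intermediate
14 | 2,4-dimethoxy-3-(triisopropylsilyloxy)phenol | COc1ccc(O)c(OC)c1O[Si](C(C)C)(C(C)C)C(C)C | intermediate
15 | 1-({2-[3,4-dimethoxy-2,5-bis(triisopropylsilyloxy)phenyl]prop-2-en-1-yl}oxy)-2,4-dimethoxy-3-(triisopropylsilyloxy)benzene | C=C(COc1ccc(OC)c(O[Si](C(C)C)(C(C)C)C(C)C)c1OC)c1cc(O[Si](C(C)C)(C(C)C)C(C)C)c(OC)c(OC)c1O[Si](C(C)C)(C(C)C)C(C)C | intermediate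
16 | 6-{2-[3,4-dimethoxy-2,5-bis(triisopropylsilyloxy)phenyl]prop-2-en-1-yl}-2,4-dimethoxy-3-(triisopropylsilyloxy)cyclohexa-2,4-dien-1-one (racemic) | O=C1C(CC(=C)c2cc(O[Si](C(C)C)(C(C)C)C(C)C)c(OC)c(OC)c2O[Si](C(C)C)(C(C)C)C(C)C)C=C(OC)C(O[Si](C(C)C)(C(C)C)C(C)C)=C1OC | intermediate
17 | 6-{2-[3,4-dimethoxy-2,5-bis(triisopropylsilyloxy)phenyl]prop-2-en-1-yl}-2,4-dimethoxy-3-(triisopropylsilyloxy)phenol | C=C(Cc1cc(OC)c(O[Si](C(C)C)(C(C)C)C(C)C)c(OC)c1O)c1cc(O[Si](C(C)C)(C(C)C)C(C)C)c(OC)c(OC)c1O[Si](C(C)C)(C(C)C)C(C)C | intermediate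
18 | 5-[3-(2,4-dihydroxy-3,5-dimethoxyphenyl)prop-1-en-2-yl]-2,3-dimethoxybenzene-1,4-diol | C=C(Cc1cc(OC)c(O)c(OC)c1O)c1cc(O)c(OC)c(OC)c1O | intermediate
19 | 5-[3-(2,4-dihydroxy-3,5-dimethoxyphenyl)prop-1-en-2-yl]-2,3-dimethoxy-1,4-benzoquinone | COC1=C(OC)C(=O)C(C(=C)Cc2cc(OC)c(O)c(OC)c2O)=CC1=O | intermediate
20 | 4-hydroxy-6-(7-hydroxy-6,8-dimethoxychroman-3-ylidene)-2,3-dimethoxycyclohexa-2,4-dien-1-one | COC1=C(OC)C(=O)C(=C2COc3c(cc(OC)c(O)c3OC)C2)C=C1O | intermediate
21 | 5-[(3S)-7-hydroxy-6,8-dimethoxy-3,4-dihydro-2H-chromen-3-yl]-2,3-dimethoxy-1,4-benzoquinone | COC1=C(OC)C(=O)C([C@H]2COc3c(cc(OC)c(O)c3OC)C2)=CC1=O | target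

**Step count**

Total: 13 steps. Longest linear sequence: 11 steps (steps 1–6, then 9–13, from 1 to 21); the ring A branch is 2 steps (7–8).

**Steps most likely to fail**

Step 13 (proposed new method). Three processes may defeat it: uncatalysed cyclisation giving racemic product; isomerisation of the dienol by a 1,5-hydrogen shift from C4 to the aromatic isoflav-3-ene hydroquinone instead of protonation at C3; and racemisation of the product through the reverse tautomerisation. The fallback uses known reaction types only, sets out from 17 and returns at 21. Catalytic enantioselective anti-Markovnikov hydroboration of the 1,1-disubstituted aryl alkene of 17 with pinacolborane (chiral cobalt iminopyridine–oxazoline or copper–bisphosphine catalyst; excess borane, since the free phenol consumes one equivalent as a borate that is hydrolysed on work-up) should give 6-{(2S)-2-[3,4-dimethoxy-2,5-bis(triisopropylsilyloxy)phenyl]-3-(4,4,5,5-tetramethyl-1,3,2-dioxaborolan-2-yl)propyl}-2,4-dimethoxy-3-(triisopropylsilyloxy)phenol F1, with C3 already set. Oxidation with NaBO3 should give (2S)-2-[3,4-dimethoxy-2,5-bis(triisopropylsilyloxy)phenyl]-3-[2-hydroxy-3,5-dimethoxy-4-(triisopropylsilyloxy)phenyl]propan-1-ol F2. Intramolecular Mitsunobu etherification (PPh3, DIAD) of the C8a phenol with the primary alcohol closes the pyran ring without touching C3 and should give (3S)-3-[3,4-dimethoxy-2,5-bis(triisopropylsilyloxy)phenyl]-6,8-dimethoxy-7-(triisopropylsilyloxy)chroman F3. Buffered TBAF/AcOH under argon should give 5-[(3S)-7-hydroxy-6,8-dimethoxychroman-3-yl]-2,3-dimethoxybenzene-1,4-diol F4, and Ag2O oxidation of F4 gives 21. No vinylquinone is involved in this sequence.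

Step 12. The vinylquinone may cyclise without stereocontrol on the silver oxide surface or during handling, dimerise by Diels–Alder reaction, or the C7 phenol (para to the benzylic CH2) may be over-oxidised to a quinone methide. The fallback sets out from 18 and returns at 21: the quinone is not prepared separately. Instead 18 is oxidised in homogeneous solution by redox exchange with 1.0 equiv of 1,4-benzoquinone (higher potential; its by-product hydroquinone is only a weak acid) at −60 °C in the presence of the appropriate enantiomer of the chiral phosphoric acid, so that 19 is consumed as it forms. This fallback makes no new compound (F0).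

Step 10. At 190 °C the newly formed phenol may add to the electron-rich 1,1-disubstituted styrene (5-exo Markovnikov closure to a 2-methyl-2-aryl-2,3-dihydrobenzofuran), or the ether may fragment. The fallback makes the C4–C4a bond before the styrene exists; it sets out from 14 and 7 and returns at 18. O-Alkylation of 14 with 2,3-dibromopropene (K2CO3, acetone) should give 1-[(2-bromoprop-2-en-1-yl)oxy]-2,4-dimethoxy-3-(triisopropylsilyloxy)benzene F5. Claisen rearrangement of this small ether in PhNEt2 should give 6-(2-bromoprop-2-en-1-yl)-2,4-dimethoxy-3-(triisopropylsilyloxy)phenol F6. Silylation (TIPSCl, imidazole), so that the phenol cannot close onto the alkenyl bromide under palladium, gives 1-(2-bromoprop-2-en-1-yl)-3,5-dimethoxy-2,4-bis(triisopropylsilyloxy)benzene F7. Suzuki coupling of F7 with boronate 7 (Pd(OAc)2, SPhos, K3PO4) should give 1-{2-[3,4-dimethoxy-2,5-bis(triisopropylsilyloxy)phenyl]prop-2-en-1-yl}-3,5-dimethoxy-2,4-bis(triisopropylsilyloxy)benzene F8, and buffered TBAF/AcOH under argon converts F8 into 18.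

**Further compounds**

F1 | step 13 | 6-{(2S)-2-[3,4-dimethoxy-2,5-bis(triisopropylsilyloxy)phenyl]-3-(4,4,5,5-tetramethyl-1,3,2-dioxaborolan-2-yl)propyl}-2,4-dimethoxy-3-(triisopropylsilyloxy)phenol | CC1(C)OB(C[C@@H](Cc2cc(OC)c(O[Si](C(C)C)(C(C)C)C(C)C)c(OC)c2O)c2cc(O[Si](C(C)C)(C(C)C)C(C)C)c(OC)c(OC)c2O[Si](C(C)C)(C(C)C)C(C)C)OC1(C)C
F2 | step 13 | (2S)-2-[3,4-dimethoxy-2,5-bis(triisopropylsilyloxy)phenyl]-3-[2-hydroxy-3,5-dimethoxy-4-(triisopropylsilyloxy)phenyl]propan-1-ol | OC[C@@H](Cc1cc(OC)c(O[Si](C(C)C)(C(C)C)C(C)C)c(OC)c1O)c1cc(O[Si](C(C)C)(C(C)C)C(C)C)c(OC)c(OC)c1O[Si](C(C)C)(C(C)C)C(C)C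
F3 | step 13 | (3S)-3-[3,4-dimethoxy-2,5-bis(triisopropylsilyloxy)phenyl]-6,8-dimethoxy-7-(triisopropylsilyloxy)chroman | COc1c(OC)c(O[Si](C(C)C)(C(C)C)C(C)C)c([C@H]2COc3c(cc(OC)c(O[Si](C(C)C)(C(C)C)C(C)C)c3OC)C2)cc1O[Si](C(C)C)(C(C)C)C(C)C
F4 | step 13 | 5-[(3S)-7-hydroxy-6,8-dimethoxychroman-3-yl]-2,3-dimethoxybenzene-1,4-diol | COc1c(OC)c(O)c([C@H]2COc3c(cc(OC)c(O)c3OC)C2)cc1O
F0 | step 12 | none | none
F5 | step 10 | 1-[(2-bromoprop-2-en-1-yl)oxy]-2,4-dimethoxy-3-(triisopropylsilyloxy)benzene | C=C(Br)COc1ccc(OC)c(O[Si](C(C)C)(C(C)C)C(C)C)c1OC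
F6 | step 10 | 6-(2-bromoprop-2-en-1-yl)-2,4-dimethoxy-3-(triisopropylsilyloxy)phenol | C=C(Br)Cc1cc(OC)c(O[Si](C(C)C)(C(C)C)C(C)C)c(OC)c1O
F7 | step 10 | 1-(2-bromoprop-2-en-1-yl)-3,5-dimethoxy-2,4-bis(triisopropylsilyloxy)benzene | C=C(Br)Cc1cc(OC)c(O[Si](C(C)C)(C(C)C)C(C)C)c(OC)c1O[Si](C(C)C)(C(C)C)C(C)C
F8 | step 10 | 1-{2-[3,4-dimethoxy-2,5-bis(triisopropylsilyloxy)phenyl]prop-2-en-1-yl}-3,5-dimethoxy-2,4-bis(triisopropylsilyloxy)benzene | C=C(Cc1cc(OC)c(O[Si](C(C)C)(C(C)C)C(C)C)c(OC)c1O[Si](C(C)C)(C(C)C)C(C)C)c1cc(O[Si](C(C)C)(C(C)C)C(C)C)c(OC)c(OC)c1O[Si](C(C)C)(C(C)C)C(C)C
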